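## Retrosynthetic overview

1. The target is disconnected at the C8 ester: the C8 alcohol plus tigloyl chloride (last step).
2. The ten-membered carbocycle and the trans-fused α-methylene lactone are formed together by a chromium-mediated intramolecular 2-(methoxycarbonyl)allylation of a Z-enal (C6–C7 bond); the allylic bromide comes from cross-metathesis with methyl 2-(bromomethyl)acrylate.
3. Key step: the 3(2H)-furanone and its quaternary C10 centre arise from a gold-catalysed cycloisomerisation of a 2-hydroxy-2-alkynyl ketone with a 1,2-methyl shift (C1→C10) that relays the carbinol configuration.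
4. The hydroxy ketone comes from a boron aldol with acrolein (C8–C9) and a proposed enantioselective zinc-mediated mono-alkynylation of biacetyl with the silylated (Z)-enynol (C1–C2).
5. Ring order: furanone first, then the ten-membered ring and the lactone in one operation.

Assumption: germacrane numbering (C1–C15) is used for positions, and compounds 1, 3, 7, 14 and 20 are taken as commercial.

## Route

Step 1
Reactants: 1 (Z)-3-methylpent-2-en-4-yn-1-ol
Product: 2 triethyl{[(2Z)-3-methylpent-2-en-4-yn-1-yl]oxy}silane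
Conditions: TESCl, imidazole, CH2Cl2, 0 °C
Reagents that add atoms: triethylsilyl chloride, CC[Si](Cl)(CC)CC
Why: Standard silylation of a primary alcohol; the terminal alkyne and the Z-olefin are untouched.

Step 2
Reactants: 2 triethyl{[(2Z)-3-methylpent-2-en-4-yn-1-yl]oxy}silane; 3 butane-2,3-dione
Product: 6 (3R,6Z)-3-hydroxy-3,6-dimethyl-8-(triethylsilyloxy)oct-6-en-4-yn-2-one, via methylzinc acetylide 4 (not isolated), via methylzinc alkoxide 5 (not isolated)
Conditions: Me2Zn (1.2 equiv), enantiopure ProPhenol [2,6-bis{[2-(hydroxydiphenylmethyl)pyrrolidin-1-yl]methyl}-4-methylphenol] (20 mol%), toluene, 23 °C, 1 h; then biacetyl (slight excess, slow addition), −20 °C; then H2O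
Reagents that add atoms: none
Why: Proposed new method: desymmetrising enantioselective mono-alkynylation of a symmetric 1,2-diketone by a dinuclear zinc–ProPhenol catalyst, in which Me2Zn deprotonates the terminal alkyne of 2 (methane is lost) to give the methylzinc acetylide, biacetyl binds in its s-cis form as a five-membered chelate to one zinc of the chiral dinuclear pocket while the acetylide sits on the other zinc, so the alkynyl group (which transfers faster than methyl) is delivered to one enantioface of one of the two equivalent carbonyls and sets the (3R) carbinol (whichever ligand antipode gives this configuration is used), and the tertiary zinc alkoxide formed no longer offers an activated 1,2-dicarbonyl so addition stops after one carbonyl; the closest known reaction types are the zinc–ProPhenol alkynylation of aldehydes and the zinc-mediated asymmetric alkynylation of α-keto esters and trifluoromethyl ketones.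

Step 3
Reactants: 6 (3R,6Z)-3-hydroxy-3,6-dimethyl-8-(triethylsilyloxy)oct-6-en-4-yn-2-one; 7 acrolein
Product: 10 (3R,6R,9Z)-3,6-dihydroxy-6,9-dimethyl-11-(triethylsilyloxy)undeca-1,9-dien-7-yn-5-one, via bis-boryl enolate 8 (not isolated), via boron aldolate 9 (not isolated)
Conditions: (−)-Ipc2BCl (2.3 equiv), Et3N, Et2O, 0 °C; 7, −78 → −20 °C; then H2O2, MeOH, pH 7 buffer
Reagents that add atoms: none
Why: Paterson boron aldol of a methyl ketone: the first equivalent of reagent masks the tertiary hydroxyl as its borinate, the second forms the enol borinate at the only enolisable position, and reagent-controlled 1,2-addition to acrolein sets the C8 carbinol as (3R) (the antipodal reagent is used if the facial sense proves opposite).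

Step 4
Reactants: 10 (3R,6R,9Z)-3,6-dihydroxy-6,9-dimethyl-11-(triethylsilyloxy)undeca-1,9-dien-7-yn-5-one
Product: 11 (3R,6R,9Z)-3-(tert-butyldimethylsilyloxy)-6-hydroxy-6,9-dimethyl-11-(triethylsilyloxy)undeca-1,9-dien-7-yn-5-one
Conditions: TBSCl, imidazole, DMF, 25 °C
Reagents that add atoms: tert-butyldimethylsilyl chloride, CC(C)(C)[Si](C)(C)Cl
Why: Chemoselective silylation: the secondary allylic alcohol reacts, the hindered tertiary propargylic alcohol does not.

Step 5
Reactants: 11 (3R,6R,9Z)-3-(tert-butyldimethylsilyloxy)-6-hydroxy-6,9-dimethyl-11-(triethylsilyloxy)undeca-1,9-dien-7-yn-5-one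
Product: 12 (2R)-2-[(2R)-2-(tert-butyldimethylsilyloxy)but-3-en-1-yl]-2-methyl-5-[(2Z)-4-(triethylsilyloxy)but-2-en-2-yl]furan-3(2H)-one
Conditions: AuCl3 (5 mol%), CH2Cl2, 23 °C
Reagents that add atoms: none
Why: Gold-catalysed cycloisomerisation of a 2-hydroxy-2-alkynyl ketone (heterocyclisation followed by an α-ketol-type 1,2-alkyl shift): the C10 carbonyl oxygen adds 5-endo to the activated alkyne, the methyl group migrates from C1 to the oxocarbenium carbon C10 on the face it already occupies while C1 becomes the ketone, and protodeauration releases the furanone, so the (R)-carbinol is relayed into the (R)-configured quaternary C10.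

Step 6
Reactants: 12 (2R)-2-[(2R)-2-(tert-butyldimethylsilyloxy)but-3-en-1-yl]-2-methyl-5-[(2Z)-4-(triethylsilyloxy)but-2-en-2-yl]furan-3(2H)-one
Product: 13 (2Z)-3-{(5R)-5-[(2R)-2-(tert-butyldimethylsilyloxy)but-3-en-1-yl]-5-methyl-4-oxo-4,5-dihydrofuran-2-yl}but-2-enal
Conditions: (COCl)2, DMSO, CH2Cl2, −78 → −30 °C; then Et3N
Reagents that add atoms: none
Why: Swern oxidation applied directly to a primary triethylsilyl ether (the chlorosulfonium reagent cleaves primary TES ethers and oxidises in the same pot, the secondary TBS ether is inert), and the Z-enal geometry is kept at low temperature.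

Step 7
Reactants: 13 (2Z)-3-{(5R)-5-[(2R)-2-(tert-butyldimethylsilyloxy)but-3-en-1-yl]-5-methyl-4-oxo-4,5-dihydrofuran-2-yl}but-2-enal; 14 methyl 2-(bromomethyl)prop-2-enoate
Product: 15 methyl (2Z,4R)-2-(bromomethyl)-4-(tert-butyldimethylsilyloxy)-5-{(2R)-2-methyl-3-oxo-5-[(2Z)-4-oxobut-2-en-2-yl]-2,3-dihydrofuran-2-yl}pent-2-enoate
Conditions: the acrylate in fivefold excess, second-generation Hoveyda–Grubbs catalyst [RuCl2(H2IMes)(=CH-C6H4-2-OiPr)] (10 mol%), CH2Cl2, 40 °C
Reagents that add atoms: none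
Why: Olefin cross-metathesis between the only monosubstituted alkene and the 1,1-disubstituted acrylate (which does not homodimerise) gives the trisubstituted enoate with loss of ethene, while the trisubstituted, conjugated and furanone double bonds do not react; the enoate geometry is unimportant because the allylmetal formed next equilibrates.

Step 8
Reactants: 15 methyl (2Z,4R)-2-(bromomethyl)-4-(tert-butyldimethylsilyloxy)-5-{(2R)-2-methyl-3-oxo-5-[(2Z)-4-oxobut-2-en-2-yl]-2,3-dihydrofuran-2-yl}pent-2-enoate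
Product: 18 (6R,7S,8R,10R)-8-O-(tert-butyldimethylsilyl) ether of the 8-desacyl target, via allylchromium species 16 (not isolated), via seco chromium alkoxide 17 (not isolated)
Conditions: CrCl2 (8 equiv), THF, 0.002 M (slow addition of the bromide), 25 °C; aqueous work-up
Reagents that add atoms: none
Why: Intramolecular Nozaki–Hiyama–Kishi-type (chromium Barbier) allylation: divalent chromium inserts into the allylic C–Br bond, the allylchromium adds through C7 to the Z-enal in a cyclic six-membered transition state, and the chromium alkoxide closes onto the methyl ester to give the α-methylene lactone; the trans ring fusion (H6/H7 anti) and the face of attack are expected from macrocyclic control by the C8 silyloxy centre and the rigid furanone/Z-olefin segment rather than from the acyclic preference of such reagents, and the step sets C6 and C7 while closing the ten-membered ring.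

Step 9
Reactants: 18 (6R,7S,8R,10R)-8-O-(tert-butyldimethylsilyl) ether of the 8-desacyl target
Product: 19 (6R,7R,8R,10R)-8-hydroxy lactone (8-desacyl target)
Conditions: HF·pyridine, THF/pyridine, 0 → 25 °C
Reagents that add atoms: none
Why: Fluoride-mediated desilylation under buffered acidic conditions that the α-methylene lactone and the furanone tolerate; no stereocentre is touched (the C7 descriptor changes only through CIP priorities).

Step 10
Reactants: 19 (6R,7R,8R,10R)-8-hydroxy lactone (8-desacyl target); 20 (E)-2-methylbut-2-enoyl chloride (tigloyl chloride)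
Product: 21 atripliciolide tiglate
Conditions: pyridine, DMAP (10 mol%), CH2Cl2, 0 °C
Reagents that add atoms: none
Why: DMAP-catalysed acylation of the secondary C8 alcohol with the acid chloride, with retention at C8 and of the E-configured tiglate double bond.

## Compound list

1 | (Z)-3-methylpent-2-en-4-yn-1-ol | C#C/C(C)=C\CO | starting material
2 | triethyl{[(2Z)-3-methylpent-2-en-4-yn-1-yl]oxy}silane | C#C/C(C)=C\CO[Si](CC)(CC)CC | intermediate
3 | butane-2,3-dione (biacetyl) | CC(=O)C(C)=O | starting material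
4 | methylzinc acetylide of 2 | C[Zn]C#C/C(C)=C\CO[Si](CC)(CC)CC | intermediate
5 | methylzinc alkoxide of 6 | CC(=O)[C@](C)(O[Zn]C)C#C/C(C)=C\CO[Si](CC)(CC)CC | intermediate
6 | (3R,6Z)-3-hydroxy-3,6-dimethyl-8-(triethylsilyloxy)oct-6-en-4-yn-2-one | CC(=O)[C@](C)(O)C#C/C(C)=C\CO[Si](CC)(CC)CC | intermediate
7 | acrolein (prop-2-enal) | C=CC=O | starting material
8 | enol diisopinocampheylborinate of 6 with the tertiary oxygen also borylated | C=C(OB([C@H]1[C@H](C)[C@H]2C[C@@H](C1)C2(C)C)[C@H]1[C@H](C)[C@H]2C[C@@H](C1)C2(C)C)[C@](C)(OB([C@H]1[C@H](C)[C@H]2C[C@@H](C1)C2(C)C)[C@H]1[C@H](C)[C@H]2C[C@@H](C1)C2(C)C)C#C/C(C)=C\CO[Si](CC)(CC)CC | intermediate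
9 | bis(diisopinocampheylboryl) aldolate of 10 | C=C[C@H](OB([C@H]1[C@H](C)[C@H]2C[C@@H](C1)C2(C)C)[C@H]1[C@H](C)[C@H]2C[C@@H](C1)C2(C)C)CC(=O)[C@](C)(OB([C@H]1[C@H](C)[C@H]2C[C@@H](C1)C2(C)C)[C@H]1[C@H](C)[C@H]2C[C@@H](C1)C2(C)C)C#C/C(C)=C\CO[Si](CC)(CC)CC | intermediate
10 | (3R,6R,9Z)-3,6-dihydroxy-6,9-dimethyl-11-(triethylsilyloxy)undeca-1,9-dien-7-yn-5-one | C=C[C@H](O)CC(=O)[C@](C)(O)C#C/C(C)=C\CO[Si](CC)(CC)CC | intermediate
11 | (3R,6R,9Z)-3-(tert-butyldimethylsilyloxy)-6-hydroxy-6,9-dimethyl-11-(triethylsilyloxy)undeca-1,9-dien-7-yn-5-one | C=C[C@H](O[Si](C)(C)C(C)(C)C)CC(=O)[C@](C)(O)C#C/C(C)=C\CO[Si](CC)(CC)CC | intermediate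
12 | (2R)-2-[(2R)-2-(tert-butyldimethylsilyloxy)but-3-en-1-yl]-2-methyl-5-[(2Z)-4-(triethylsilyloxy)but-2-en-2-yl]furan-3(2H)-one | C=C[C@H](O[Si](C)(C)C(C)(C)C)C[C@@]1(C)OC(/C(C)=C\CO[Si](CC)(CC)CC)=CC1=O | intermediate
13 | (2Z)-3-{(5R)-5-[(2R)-2-(tert-butyldimethylsilyloxy)but-3-en-1-yl]-5-methyl-4-oxo-4,5-dihydrofuran-2-yl}but-2-enal | C=C[C@H](O[Si](C)(C)C(C)(C)C)C[C@@]1(C)OC(/C(C)=C\C=O)=CC1=O | intermediate
14 | methyl 2-(bromomethyl)prop-2-enoate | C=C(CBr)C(=O)OC | starting material
15 | methyl (2Z,4R)-2-(bromomethyl)-4-(tert-butyldimethylsilyloxy)-5-{(2R)-2-methyl-3-oxo-5-[(2Z)-4-oxobut-2-en-2-yl]-2,3-dihydrofuran-2-yl}pent-2-enoate | COC(=O)/C(CBr)=C/[C@H](O[Si](C)(C)C(C)(C)C)C[C@@]1(C)OC(/C(C)=C\C=O)=CC1=O | intermediate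
16 | allylchromium dichloride from 15 (C13–Cr; C7=C11 geometry equilibrating) | COC(=O)C(C[Cr](Cl)Cl)=C[C@H](O[Si](C)(C)C(C)(C)C)C[C@@]1(C)OC(/C(C)=C\C=O)=CC1=O | intermediate
17 | (6R,7S,8R,10R) seco hydroxy ester as its chromium alkoxide: ten-membered carbocycle with C6–O–CrCl2, C7–C(=CH2)CO2Me, C8–OTBS | COC(=O)C(=C)[C@H]1[C@H](O[Cr](Cl)Cl)/C=C(/C)C2=CC(=O)[C@@](C)(C[C@H]1O[Si](C)(C)C(C)(C)C)O2 | intermediate
18 | (6R,7S,8R,10R)-8-O-(tert-butyldimethylsilyl) ether of the 8-desacyl target | C=C1C(=O)O[C@@H]2/C=C(/C)C3=CC(=O)[C@@](C)(C[C@@H](O[Si](C)(C)C(C)(C)C)[C@@H]12)O3 | intermediate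
19 | (6R,7R,8R,10R)-8-hydroxy lactone (8-desacyl target) | C=C1C(=O)O[C@@H]2/C=C(/C)C3=CC(=O)[C@@](C)(C[C@@H](O)[C@@H]12)O3 | intermediate
20 | (E)-2-methylbut-2-enoyl chloride (tigloyl chloride) | C/C=C(\C)C(=O)Cl | starting material
21 | atripliciolide tiglate, (6R,7R,8R,10R) | C=C1C(=O)O[C@@H]2/C=C(/C)C3=CC(=O)[C@@](C)(C[C@@H](OC(=O)/C(C)=C/C)[C@@H]12)O3 | target

## Step count and risks

Total steps: 10. Longest linear sequence: 10 (from 1).

Most likely to fail:

**Step 2 (the proposed mono-alkynylation of biacetyl).** Enantioselectivity is unproven on a 1,2-diketone, biacetyl can enolise and self-condense on zinc, and methyl transfer from Me2Zn can compete. The fallback uses known chemistry and sets out from 2. Alkyne 2 is added to methyl pyruvate under the established enantioselective direct alkynylation of α-keto esters (CuOtBu with a chiral prolinol-phosphine ligand) to give methyl (2R,5Z)-2-hydroxy-2,5-dimethyl-7-(triethylsilyloxy)hept-5-en-3-ynoate F1. Treatment with Me(MeO)NH·HCl and i-PrMgCl gives the Weinreb amide (2R,5Z)-2-hydroxy-N-methoxy-N,2,5-trimethyl-7-(triethylsilyloxy)hept-5-en-3-ynamide F2, and excess MeMgBr then delivers the methyl ketone, returning to the route at 6.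

**Step 7 (cross-metathesis).** A hindered allylic silyl ether and an electron-poor 1,1-disubstituted acrylate are both slow partners. The fallback sets out from 12 and builds the allylic bromide stepwise. Cleavage of the terminal alkene (OsO4 cat., NMO, then NaIO4; the isolated vinyl group should react ahead of the acceptor-conjugated C4=C5 bond) gives (2R)-2-(tert-butyldimethylsilyloxy)-3-{(2R)-2-methyl-3-oxo-5-[(2Z)-4-(triethylsilyloxy)but-2-en-2-yl]-2,3-dihydrofuran-2-yl}propanal F3. A Morita–Baylis–Hillman reaction with methyl acrylate (DABCO) gives the adduct methyl 2-[(2R)-2-(tert-butyldimethylsilyloxy)-1-hydroxy-3-(furanonyl)propyl]prop-2-enoate F4 as both carbinol epimers. SN2' bromination (NBS, Me2S) gives methyl (2Z,4R)-2-(bromomethyl)-4-(tert-butyldimethylsilyloxy)-5-{(2R)-2-methyl-3-oxo-5-[(2Z)-4-(triethylsilyloxy)but-2-en-2-yl]-2,3-dihydrofuran-2-yl}pent-2-enoate F5. Swern oxidation of the primary TES ether (i-Pr2NEt as base) returns to the route at 15.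

**Step 8 (macrocyclisation).** Oligomerisation and attack on the furanone ketone (a five-membered alternative) are possible. Acyclic 2-(alkoxycarbonyl)allylchromium reagents tend to give cis lactones, so the cis-fused epimer is a realistic outcome; the facial sense is a prediction, not a precedent on this substrate. The fallback sets out from 15 and corrects the stereocentre after ring closure instead of relying on the transition state. If the chromium closure gives mainly the (6S,7S,8R,10R) cis-fused 6-epimer F6, the lactone is opened (LiOH, THF/H2O, 0 °C) to the (6S,7S,8R,10R) hydroxy acid F7. Mitsunobu lactonisation (PPh3, DIAD, THF) then inverts C6 and returns to the route at 18.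

Further compounds
F1 | step 2 | methyl (2R,5Z)-2-hydroxy-2,5-dimethyl-7-(triethylsilyloxy)hept-5-en-3-ynoate | COC(=O)[C@](C)(O)C#C/C(C)=C\CO[Si](CC)(CC)CC
F2 | step 2 | (2R,5Z)-2-hydroxy-N-methoxy-N,2,5-trimethyl-7-(triethylsilyloxy)hept-5-en-3-ynamide | CON(C)C(=O)[C@](C)(O)C#C/C(C)=C\CO[Si](CC)(CC)CC
F3 | step 7 | (2R)-2-(tert-butyldimethylsilyloxy)-3-{(2R)-2-methyl-3-oxo-5-[(2Z)-4-(triethylsilyloxy)but-2-en-2-yl]-2,3-dihydrofuran-2-yl}propanal | O=C[C@H](O[Si](C)(C)C(C)(C)C)C[C@@]1(C)OC(/C(C)=C\CO[Si](CC)(CC)CC)=CC1=O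
F4 | step 7 | methyl 2-[(2R)-2-(tert-butyldimethylsilyloxy)-1-hydroxy-3-{(2R)-2-methyl-3-oxo-5-[(2Z)-4-(triethylsilyloxy)but-2-en-2-yl]-2,3-dihydrofuran-2-yl}propyl]prop-2-enoate (both C1 epimers) | C=C(C(=O)OC)C(O)[C@H](O[Si](C)(C)C(C)(C)C)C[C@@]1(C)OC(/C(C)=C\CO[Si](CC)(CC)CC)=CC1=O
F5 | step 7 | methyl (2Z,4R)-2-(bromomethyl)-4-(tert-butyldimethylsilyloxy)-5-{(2R)-2-methyl-3-oxo-5-[(2Z)-4-(triethylsilyloxy)but-2-en-2-yl]-2,3-dihydrofuran-2-yl}pent-2-enoate | COC(=O)/C(CBr)=C/[C@H](O[Si](C)(C)C(C)(C)C)C[C@@]1(C)OC(/C(C)=C\CO[Si](CC)(CC)CC)=CC1=O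
F6 | step 8 | (6S,7S,8R,10R) cis-fused 6-epimer of 18 | C=C1C(=O)O[C@H]2/C=C(/C)C3=CC(=O)[C@@](C)(C[C@@H](O[Si](C)(C)C(C)(C)C)[C@@H]12)O3
F7 | step 8 | (6S,7S,8R,10R) seco hydroxy acid (C6–OH, C7–C(=CH2)CO2H, C8–OTBS) | OC(=O)C(=C)[C@H]1[C@@H](O)/C=C(/C)C2=CC(=O)[C@@](C)(C[C@H]1O[Si](C)(C)C(C)(C)C)O2
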